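**Plan**
- Retrosynthetic cuts, in order: the C12–O acetate (Mitsunobu inversion) and C2–O acetate; C3–C4 (ring B); C8–C17 (γ-lactone); C6–C7 (chlorovinyl side chain); C2–C3 (sulfone opening of a temporary lactone); last, C1–C10 and C13–C14 together.
- Enabling feature: ring A (C1, C10, C11, C12, C13, C14) is a cyclohexene with oxygen on C12 para to the quaternary C1, and O9 is 1,4-related to C2 through C10–C1. A methacrylate on O9 and a 2-silyloxydiene C10=C11–C12=C13 can therefore combine intramolecularly through a temporary five-membered lactone O9–C2(=O).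
- Forward order: threitol-derived dienyl methacrylate → ring A plus temporary lactone (cycloaddition) → lactone opened at C2 by a sulfonyl carbanion (adds C3) → chlorovinyl fragment (C4–C6) joined at C7 → γ-lactone (C7, C8, C17, C19) by Reformatsky closure → ring B by C3–C4 alkylation → acetates.
- Stereochemistry: C9 from L-threitol; C10 and C1 from C9 (A(1,3) strain with the C20 methyl, trans ring fusion); C11 by kinetic protonation; C12 by Luche reduction then Mitsunobu inversion; C7 by Felkin–Anh addition; C8 and C17 in the Reformatsky closure; C2 by hydride reduction in ring B; C5=C6 geometry from syn carboalumination.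

Key step: step 9

Remark: locants follow the briarane skeleton (C1 quaternary ring-fusion carbon, C2–C9 in ring B, C10–C14 in ring A, C17–C19 in the lactone, methyls C15/C16/C18/C20 on C1/C5/C17/C11); β is the face of ring A that carries C15; TBS = tert-butyldimethylsilyl, PMB = 4-methoxybenzyl.

**Route**

Step 1
Reactants: 1 prop-2-yn-1-ol
Product: 3 (E)-3-chloro-2-methylprop-2-en-1-ol, via alkenylalane 2 (not isolated)
Conditions: Me3Al (3 equiv), Cp2ZrCl2 (0.25 equiv), CH2Cl2, 0 °C to rt; then N-chlorosuccinimide, THF, −30 to 0 °C; aqueous work-up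
Reagents that add atoms: trimethylaluminium C[Al](C)C; N-chlorosuccinimide O=C1CCC(=O)N1Cl
Why: Zirconium-catalysed Negishi carboalumination adds methyl and aluminium syn across the alkyne (methyl to the internal carbon) and chlorodealumination proceeds with retention, so chlorine ends cis to the methyl group as the C5=C6 geometry requires.

Step 2
Reactants: 3 (E)-3-chloro-2-methylprop-2-en-1-ol
Product: 4 (E)-tert-butyl[(3-chloro-2-methylprop-2-en-1-yl)oxy]dimethylsilane (fragment C4–C6 with C16)
Conditions: TBSCl, imidazole, CH2Cl2, 0 °C to rt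
Reagents that add atoms: tert-butyldimethylsilyl chloride CC(C)(C)[Si](C)(C)Cl
Why: Silyl ether formation protects the allylic alcohol (later C4–O) against the organolithium chemistry of step 16.

Step 3
Reactants: 5 L-threitol
Product: 6 (2R,4S,5S)-4-(hydroxymethyl)-2-(4-methoxyphenyl)-1,3-dioxan-5-ol
Conditions: 4-MeOC6H4CH(OMe)2 (1.0 equiv), camphorsulfonic acid (cat.), DMF, 50 °C, reduced pressure
Reagents that add atoms: 4-methoxybenzaldehyde dimethyl acetal COC(OC)c1ccc(OC)cc1
Why: Acid-catalysed transacetalization under thermodynamic control should favour the six-membered 1,3-dioxane with equatorial aryl and CH2OH groups, which leaves one primary hydroxyl (later C7) and one secondary hydroxyl (later C9, already in its final configuration from the chiral pool) free.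

Step 4
Reactants: 6 (2R,4S,5S)-4-(hydroxymethyl)-2-(4-methoxyphenyl)-1,3-dioxan-5-ol
Product: 7 (2R,4S,5S)-4-[(tert-butyldimethylsilyloxy)methyl]-2-(4-methoxyphenyl)-1,3-dioxan-5-ol
Conditions: TBSCl (1.05 equiv), imidazole, CH2Cl2, −20 °C
Reagents that add atoms: tert-butyldimethylsilyl chloride CC(C)(C)[Si](C)(C)Cl
Why: Selective silylation of the primary hydroxyl over the axial secondary ring hydroxyl on steric grounds.

Step 5
Reactants: 7 (2R,4S,5S)-4-[(tert-butyldimethylsilyloxy)methyl]-2-(4-methoxyphenyl)-1,3-dioxan-5-ol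
Product: 8 (2S,3S)-4-(tert-butyldimethylsilyloxy)-3-(4-methoxybenzyloxy)butane-1,2-diol
Conditions: i-Bu2AlH (3.5 equiv), CH2Cl2, −78 to 0 °C; Rochelle salt work-up
Reagents that add atoms: none
Why: Regioselective reductive opening of the 4-methoxybenzylidene acetal, in which aluminium binds the less hindered primary ring oxygen so that the PMB ether stays on the secondary oxygen (later O8) and the primary alcohol (later C10) is freed.

Step 6
Reactants: 8 (2S,3S)-4-(tert-butyldimethylsilyloxy)-3-(4-methoxybenzyloxy)butane-1,2-diol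
Product: 10 (3E,5S,6S)-7-(tert-butyldimethylsilyloxy)-5-hydroxy-6-(4-methoxybenzyloxy)-3-methylhept-3-en-2-one, via hydroxy aldehyde 9 (not isolated)
Conditions: TEMPO (0.1 equiv), PhI(OAc)2 (1.1 equiv), CH2Cl2, 0 °C to rt; then Ph3P=C(CH3)COCH3, rt
Reagents that add atoms: 3-(triphenyl-λ5-phosphanylidene)butan-2-one CC(=O)C(C)=P(c1ccccc1)(c1ccccc1)c1ccccc1
Why: Nitroxyl-catalysed oxidation is selective for the primary alcohol and the sensitive α-hydroxy aldehyde is trapped at once in a Wittig reaction with the stabilised ylide, which should give the E enone (C10=C11, C9 cis to the C20 methyl).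

Step 7
Reactants: 10 (3E,5S,6S)-7-(tert-butyldimethylsilyloxy)-5-hydroxy-6-(4-methoxybenzyloxy)-3-methylhept-3-en-2-one
Product: 11 (2S,3S,4E)-1-(tert-butyldimethylsilyloxy)-2-(4-methoxybenzyloxy)-5-methyl-6-oxohept-4-en-3-yl 2-methylprop-2-enoate
Conditions: methacryloyl chloride, Et3N, 4-(dimethylamino)pyridine (cat.), CH2Cl2, 0 °C
Reagents that add atoms: methacryloyl chloride C=C(C)C(Cl)=O
Why: Acylation of the allylic alcohol places the dienophile (C14=C1 with C15 and C2) on O9 as the later three-atom tether.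

Step 8
Reactants: 11 (2S,3S,4E)-1-(tert-butyldimethylsilyloxy)-2-(4-methoxybenzyloxy)-5-methyl-6-oxohept-4-en-3-yl 2-methylprop-2-enoate
Product: 12 (2S,3S,4E)-1,6-bis(tert-butyldimethylsilyloxy)-2-(4-methoxybenzyloxy)-5-methylhepta-4,6-dien-3-yl 2-methylprop-2-enoate
Conditions: TBSOTf (1.3 equiv), Et3N, CH2Cl2, −78 °C
Reagents that add atoms: tert-butyldimethylsilyl trifluoromethanesulfonate CC(C)(C)[Si](C)(C)OS(=O)(=O)C(F)(F)F
Why: Soft enolisation of the methyl ketone (silyl triflate and amine) gives the cross-conjugated 2-silyloxydiene kinetically, the ester having no α-hydrogen.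

Step 9
Reactants: 12 (2S,3S,4E)-1,6-bis(tert-butyldimethylsilyloxy)-2-(4-methoxybenzyloxy)-5-methylhepta-4,6-dien-3-yl 2-methylprop-2-enoate
Product: 13 cycloadduct: ring A with the C11=C12 TBS enol ether, trans-fused to the temporary γ-lactone O9–C2(=O) (C15 β, H10 α), C9 carrying the CH(OPMB)CH2OTBS chain
Conditions: toluene (0.005 M), 2,6-di-tert-butyl-4-methylphenol (cat.), propylene oxide (acid scavenger), 170 °C, sealed tube
Reagents that add atoms: none
Why: A thermal, concerted suprafacial [4+2] cycloaddition (intramolecular Diels–Alder reaction) joins the 2-silyloxydiene C10=C11–C12=C13 to the methacrylate alkene C14=C1 and forms C13–C14 and C1–C10 together; the closest known reaction type is the intramolecular Diels–Alder reaction of pentadienyl acrylates (ester-linked 1,3,8-nonatrienes). Ring A (C1, C10, C11, C12, C13, C14) closes as the six-membered ring of the cycloaddition, and the temporary lactone (C1, C2, O9, C9, C10) closes through the same C1–C10 bond as a five-membered ring fused to ring A, with the three-atom tether in the exo position. C10 is controlled by C9: A(1,3) strain between C9 and the C20 methyl on C11 holds the C9–H bond in the diene plane, so the O9-bound dienophile can reach only one diene face while the C8 branch lies on the other. C1 follows from the exo-tether (trans-fused) transition state, which places the C15 methyl under the diene and C2 trans to C9. The step needs trans over cis ring fusion, which the near-planar conjugated ester tether and the C11 substituent (clashing with a tether folded under the diene) should secure; regiochemistry is fixed by the tether and reinforced by the C12 silyloxy group, whose nucleophilic terminus C13 adds to C14.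

Step 10
Reactants: 13 cycloadduct (C11=C12 TBS enol ether, trans-fused temporary lactone)
Product: 14 tricyclic keto lactone: 12-ketone with 11β-methyl (H11 α)
Conditions: Bu4NF (1.05 equiv), AcOH (3 equiv), THF, −78 to −40 °C
Reagents that add atoms: none
Why: Fluoride releases the C11=C12 enolate, whose kinetic protonation by acetic acid should occur under steric approach control on the α face, away from the axial C15 methyl that screens the β face of the rigid trans-fused tricycle, giving the less stable 11β-methyl ketone (the outcome known for kinetic ketonisation of 2-methyl-3-keto steroid enolates anti to the angular methyl).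

Step 11
Reactants: 14 tricyclic keto lactone (12-ketone, 11β-methyl)
Product: 16 tricyclic enone lactone (12-ketone and C13=C14), via trimethylsilyl enol ether 15 (not isolated)
Conditions: LiN(i-Pr)2 (1.1 equiv), THF, −78 °C; Me3SiCl; then Pd(OAc)2 (1.1 equiv), MeCN, rt
Reagents that add atoms: none
Why: Kinetic deprotonation at the C13 methylene (the equatorial C11–H is hindered and poorly aligned, the lactone has no α-hydrogen), silylation and Saegusa–Ito oxidation with divalent palladium introduce C13=C14 without touching C11.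

Step 12
Reactants: 16 tricyclic enone lactone
Product: 17 tricyclic allylic alcohol lactone (12β-OH, C13=C14)
Conditions: NaBH4, CeCl3·7H2O, MeOH, −78 °C
Reagents that add atoms: none
Why: Luche reduction gives 1,2-reduction only, and axial hydride delivery to the α face of the conformationally locked enone, anti to the pseudoaxial C20 methyl, should give the 12β alcohol that step 28 inverts.

Step 13
Reactants: 17 tricyclic allylic alcohol lactone
Product: 19 β-keto sulfone (C2 ketone bearing CH2SO2Ph as C3; 9-OTBS; 12β-OTBS; C8-OPMB; C7-OTBS), via ring-opened keto sulfone diolate 18 (not isolated)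
Conditions: PhSO2CH2Li (3.3 equiv, from PhSO2CH3 and n-BuLi), THF, −78 to −20 °C; then TBSOTf (4 equiv), 2,6-lutidine, −78 to 0 °C; aqueous NH4Cl, then dilute citric acid
Reagents that add atoms: (phenylsulfonyl)methyllithium [Li]CS(=O)(=O)c1ccccc1 (made in the flask from methyl phenyl sulfone CS(=O)(=O)c1ccccc1); tert-butyldimethylsilyl trifluoromethanesulfonate CC(C)(C)[Si](C)(C)OS(=O)(=O)C(F)(F)F
Why: Nucleophilic acyl substitution (Claisen-type condensation) of the strained trans-fused lactone by the sulfonyl carbanion stops at the ketone because the β-keto sulfone is deprotonated at once, and the released O9 and O12 alkoxides are silylated in the same flask.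

Step 14
Reactants: 19 β-keto sulfone tris-silyl ether
Product: 20 C7 primary alcohol (9-OTBS, 12β-OTBS, C8-OPMB, keto sulfone)
Conditions: HF·pyridine, pyridine, THF, 0 °C
Reagents that add atoms: none
Why: Selective desilylation, the unhindered primary silyl ether being cleaved far faster than the two secondary ones.

Step 15
Reactants: 20 C7 primary alcohol
Product: 21 C7 aldehyde (α-OPMB at C8)
Conditions: Dess–Martin periodinane, NaHCO3, CH2Cl2, 0 °C to rt
Reagents that add atoms: none
Why: Dess–Martin oxidation under buffered, non-epimerising conditions gives the α-alkoxy aldehyde.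

Step 16
Reactants: 21 C7 aldehyde; 4 (E)-tert-butyl[(3-chloro-2-methylprop-2-en-1-yl)oxy]dimethylsilane
Product: 23 C7 allylic alcohol (C4-OTBS; C5=C6 chloroalkene; C7 configured as in 35), via chlorovinyllithium 22 (not isolated)
Conditions: 4 (1.6 equiv), s-BuLi, THF/Et2O/pentane, −105 °C; 21 pretreated with LiN(SiMe3)2 (1.0 equiv, THF, −78 °C) and added at −105 °C; AcOH/THF quench at −100 °C
Reagents that add atoms: none
Why: Low-temperature deprotonation of the chloroalkene gives a configurationally stable α-chlorovinyllithium carbenoid that adds 1,2 to the aldehyde (the acidic keto sulfone being masked as its lithium enolate), and Felkin–Anh addition anti to the C8 alkoxy group, reinforced by 1,3-anti induction from the C9 silyloxy group, should set C7.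

Step 17
Reactants: 23 C7 allylic alcohol
Product: 24 C7 2-bromopropanoate (both epimers at the CHBr carbon)
Conditions: 2-bromopropanoyl bromide, pyridine, CH2Cl2, −20 °C
Reagents that add atoms: 2-bromopropanoyl bromide CC(Br)C(Br)=O
Why: Acylation of the secondary allylic alcohol by the acid bromide under mild base, which does not enolise the keto sulfone, installs C17, C18 and C19.

Step 18
Reactants: 24 C7 2-bromopropanoate
Product: 25 C8 secondary alcohol
Conditions: 2,3-dichloro-5,6-dicyano-1,4-benzoquinone, CH2Cl2/pH 7 phosphate buffer, 0 °C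
Reagents that add atoms: none
Why: Oxidative cleavage of the PMB ether by electron transfer to the quinone leaves the silyl ethers, the ester and the vinyl chloride intact.

Step 19
Reactants: 25 C8 secondary alcohol
Product: 26 C8 ketone (α-acyloxy ketone)
Conditions: Dess–Martin periodinane, NaHCO3, CH2Cl2, 0 °C to rt
Reagents that add atoms: none
Why: Dess–Martin oxidation of the hindered secondary alcohol gives the α-acyloxy ketone needed for the lactone closure.

Step 20
Reactants: 26 C8 ketone
Product: 27 γ-lactone (C7, C8, C17, C19; 8-OH; configured as in 35), ring B still open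
Conditions: LiN(SiMe3)2 (1.0 equiv), THF, −78 °C; then SmI2 (2.5 equiv), THF, −78 °C; aqueous NH4Cl
Reagents that add atoms: none
Why: Intramolecular Reformatsky reaction in which the trivalent samarium enolate from the C–Br bond adds to the neighbouring C8 ketone through a five-membered transition state that keeps the bulky C6 and C9 groups anti, setting C8 (hydroxyl cis to C6) while C17 takes the preferred methyl-trans-to-C9 arrangement (equilibration in step 23 if needed), the keto sulfone being shielded from reduction as its enolate.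

Step 21
Reactants: 27 γ-lactone with C4-OTBS
Product: 28 C4 primary allylic alcohol
Conditions: HF·pyridine, pyridine, THF, 0 °C
Reagents that add atoms: none
Why: Selective desilylation of the primary allylic silyl ether in the presence of the two hindered secondary ones.

Step 22
Reactants: 28 C4 primary allylic alcohol
Product: 29 C4 allylic bromide
Conditions: CBr4, PPh3, 2,6-lutidine, CH2Cl2, −20 °C
Reagents that add atoms: carbon tetrabromide BrC(Br)(Br)Br
Why: The Appel reaction converts the primary allylic alcohol into the bromide under neutral conditions, the tertiary C8 hydroxyl not reacting.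

Step 23
Reactants: 29 C4 allylic bromide
Product: 30 ring-B-closed 3-(phenylsulfonyl) 2-ketone (ten-membered ring; both C3 epimers)
Conditions: Cs2CO3 (3 equiv), MeCN (0.002 M, slow addition), 40 °C
Reagents that add atoms: none
Why: Intramolecular SN2 C-alkylation of the soft β-keto sulfone carbanion by the allylic bromide under high dilution closes ring B at C3–C4, the cis C5=C6 alkene and the trans-substituted lactone bringing the chain ends together.

Step 24
Reactants: 30 ring-B-closed 3-(phenylsulfonyl) 2-ketone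
Product: 31 2-ketone (9-OTBS, 12β-OTBS)
Conditions: SmI2 (2.5 equiv), THF/MeOH, −78 °C
Reagents that add atoms: none
Why: Reductive desulfonylation, in which electron transfer to the ketone expels sulfinate and the samarium enolate is protonated by methanol.

Step 25
Reactants: 31 2-ketone
Product: 32 2-alcohol (C2 configured as in 35)
Conditions: NaBH4, MeOH/THF, −20 °C
Reagents that add atoms: none
Why: Hydride reduction of the C2 ketone, where attack on the face remote from the C15 methyl of the adjacent quaternary C1 (Felkin–Anh sense, ring B holding C3 gauche to C10) should give the 2S alcohol.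

Step 26
Reactants: 32 2-alcohol
Product: 33 2-acetate (9-OTBS, 12β-OTBS)
Conditions: Ac2O, 4-(dimethylamino)pyridine (cat.), pyridine, CH2Cl2, 0 °C to rt
Reagents that add atoms: acetic anhydride CC(=O)OC(C)=O
Why: Acetylation by nucleophilic catalysis of the only free secondary hydroxyl, the tertiary C8 hydroxyl being too hindered to react.

Step 27
Reactants: 33 2-acetate bis-silyl ether
Product: 34 2-acetate 8,9,12β-triol
Conditions: HF·pyridine, MeCN, 0 °C to rt
Reagents that add atoms: none
Why: Fluoride-mediated desilylation under non-basic conditions avoids acetyl migration and lactone opening.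

Step 28
Reactants: 34 2-acetate 8,9,12β-triol
Product: 35 target CNP0296164.1
Conditions: AcOH, PPh3, diisopropyl azodicarboxylate, toluene, 0 °C
Reagents that add atoms: acetic acid CC(=O)O
Why: Mitsunobu reaction, in which the allylic C12 hydroxyl is activated and displaced by acetate with inversion (SN2, attack at the neopentyl C14 being blocked) while the hindered C9 and tertiary C8 hydroxyls are not activated.

**Compound list**

1 | prop-2-yn-1-ol | C#CCO | starting material
2 | alkenylalane, (E)-Me2Al–CH=C(CH3)–CH2–O–AlMe2 | C[Al](C)OC/C(C)=C/[Al](C)C | intermediate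
3 | (E)-3-chloro-2-methylprop-2-en-1-ol | OC/C(C)=C/Cl | intermediate
4 | (E)-tert-butyl[(3-chloro-2-methylprop-2-en-1-yl)oxy]dimethylsilane | CC(C)(C)[Si](C)(C)OC/C(C)=C/Cl | intermediate
5 | L-threitol, (2S,3S)-butane-1,2,3,4-tetrol | OC[C@H](O)[C@@H](O)CO | starting material
6 | (2R,4S,5S)-4-(hydroxymethyl)-2-(4-methoxyphenyl)-1,3-dioxan-5-ol (1,3-O-(4-methoxybenzylidene)-L-threitol) | COc1ccc(cc1)[C@@H]1OC[C@H](O)[C@H](CO)O1 | intermediate
7 | (2R,4S,5S)-4-[(tert-butyldimethylsilyloxy)methyl]-2-(4-methoxyphenyl)-1,3-dioxan-5-ol | COc1ccc(cc1)[C@@H]1OC[C@H](O)[C@H](CO[Si](C)(C)C(C)(C)C)O1 | intermediate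
8 | (2S,3S)-4-(tert-butyldimethylsilyloxy)-3-(4-methoxybenzyloxy)butane-1,2-diol | OC[C@H](O)[C@H](CO[Si](C)(C)C(C)(C)C)OCc1ccc(OC)cc1 | intermediate
9 | (2R,3S)-4-(tert-butyldimethylsilyloxy)-2-hydroxy-3-(4-methoxybenzyloxy)butanal | O=C[C@H](O)[C@H](CO[Si](C)(C)C(C)(C)C)OCc1ccc(OC)cc1 | intermediate
10 | (3E,5S,6S)-7-(tert-butyldimethylsilyloxy)-5-hydroxy-6-(4-methoxybenzyloxy)-3-methylhept-3-en-2-one | CC(=O)/C(C)=C/[C@H](O)[C@H](CO[Si](C)(C)C(C)(C)C)OCc1ccc(OC)cc1 | intermediate
11 | (2S,3S,4E)-1-(tert-butyldimethylsilyloxy)-2-(4-methoxybenzyloxy)-5-methyl-6-oxohept-4-en-3-yl 2-methylprop-2-enoate | CC(=O)/C(C)=C/[C@H](OC(=O)C(C)=C)[C@H](CO[Si](C)(C)C(C)(C)C)OCc1ccc(OC)cc1 | intermediate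
12 | (2S,3S,4E)-1,6-bis(tert-butyldimethylsilyloxy)-2-(4-methoxybenzyloxy)-5-methylhepta-4,6-dien-3-yl 2-methylprop-2-enoate | C=C(O[Si](C)(C)C(C)(C)C)/C(C)=C/[C@H](OC(=O)C(C)=C)[C@H](CO[Si](C)(C)C(C)(C)C)OCc1ccc(OC)cc1 | intermediate
13 | cycloadduct: ring A with C11=C12 TBS enol ether, trans-fused to the temporary γ-lactone O9–C2(=O), C15 β, H10 α, C9 bearing CH(OPMB)CH2OTBS | CC(C)(C)[Si](C)(C)OC[C@H](OCc1ccc(OC)cc1)[C@H]1OC(=O)[C@@]2(C)CCC(O[Si](C)(C)C(C)(C)C)=C(C)[C@H]12 | intermediate
14 | tricyclic keto lactone: 12-ketone of 13 with 11β-methyl (H11 α) | CC(C)(C)[Si](C)(C)OC[C@H](OCc1ccc(OC)cc1)[C@H]1OC(=O)[C@@]2(C)CCC(=O)[C@H](C)[C@H]12 | intermediate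
15 | C12–C13 trimethylsilyl enol ether of 14 | CC(C)(C)[Si](C)(C)OC[C@H](OCc1ccc(OC)cc1)[C@H]1OC(=O)[C@@]2(C)CC=C(O[Si](C)(C)C)[C@H](C)[C@H]12 | intermediate
16 | tricyclic enone lactone: 12-ketone, C13=C14, 11β-methyl | CC(C)(C)[Si](C)(C)OC[C@H](OCc1ccc(OC)cc1)[C@H]1OC(=O)[C@@]2(C)C=CC(=O)[C@H](C)[C@H]12 | intermediate
17 | tricyclic allylic alcohol lactone: 12β-OH, C13=C14 | CC(C)(C)[Si](C)(C)OC[C@H](OCc1ccc(OC)cc1)[C@H]1OC(=O)[C@@]2(C)C=C[C@H](O)[C@H](C)[C@H]12 | intermediate
18 | ring-opened keto sulfone 9,12-diol (present as its lithium alkoxides and enolate) | CC(C)(C)[Si](C)(C)OC[C@H](OCc1ccc(OC)cc1)[C@@H](O)[C@H]1[C@@H](C)[C@@H](O)C=C[C@]1(C)C(=O)CS(=O)(=O)c1ccccc1 | intermediate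
19 | β-keto sulfone: ring A (C13=C14, 11β-methyl, 12β-OTBS) with C1 bearing C15 and the C2 ketone–CH2SO2Ph, C10 bearing the chain C9(OTBS)–C8(OPMB)–C7H2OTBS | CC(C)(C)[Si](C)(C)OC[C@H](OCc1ccc(OC)cc1)[C@@H](O[Si](C)(C)C(C)(C)C)[C@H]1[C@@H](C)[C@@H](O[Si](C)(C)C(C)(C)C)C=C[C@]1(C)C(=O)CS(=O)(=O)c1ccccc1 | intermediate
20 | C7 primary alcohol of 19 | OC[C@H](OCc1ccc(OC)cc1)[C@@H](O[Si](C)(C)C(C)(C)C)[C@H]1[C@@H](C)[C@@H](O[Si](C)(C)C(C)(C)C)C=C[C@]1(C)C(=O)CS(=O)(=O)c1ccccc1 | intermediate
21 | C7 aldehyde | O=C[C@H](OCc1ccc(OC)cc1)[C@@H](O[Si](C)(C)C(C)(C)C)[C@H]1[C@@H](C)[C@@H](O[Si](C)(C)C(C)(C)C)C=C[C@]1(C)C(=O)CS(=O)(=O)c1ccccc1 | intermediate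
22 | (E)-[3-(tert-butyldimethylsilyloxy)-1-chloro-2-methylprop-1-en-1-yl]lithium | CC(C)(C)[Si](C)(C)OC/C(C)=C(/Cl)[Li] | intermediate
23 | C7 allylic alcohol: chain C4H2OTBS–C5(CH3)=C6(Cl)–C7H(OH)–C8H(OPMB)–C9H(OTBS)– on C10, C5=C6 with Cl cis to C16 | CC(C)(C)[Si](C)(C)OC/C(C)=C(/Cl)[C@H](O)[C@H](OCc1ccc(OC)cc1)[C@@H](O[Si](C)(C)C(C)(C)C)[C@H]1[C@@H](C)[C@@H](O[Si](C)(C)C(C)(C)C)C=C[C@]1(C)C(=O)CS(=O)(=O)c1ccccc1 | intermediate
24 | C7 2-bromopropanoate of 23 | CC(C)(C)[Si](C)(C)OC/C(C)=C(/Cl)[C@H](OC(=O)C(C)Br)[C@H](OCc1ccc(OC)cc1)[C@@H](O[Si](C)(C)C(C)(C)C)[C@H]1[C@@H](C)[C@@H](O[Si](C)(C)C(C)(C)C)C=C[C@]1(C)C(=O)CS(=O)(=O)c1ccccc1 | intermediate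
25 | C8 secondary alcohol (PMB removed) | CC(C)(C)[Si](C)(C)OC/C(C)=C(/Cl)[C@H](OC(=O)C(C)Br)[C@H](O)[C@@H](O[Si](C)(C)C(C)(C)C)[C@H]1[C@@H](C)[C@@H](O[Si](C)(C)C(C)(C)C)C=C[C@]1(C)C(=O)CS(=O)(=O)c1ccccc1 | intermediate
26 | C8 ketone with C7 2-bromopropanoate | CC(C)(C)[Si](C)(C)OC/C(C)=C(/Cl)[C@H](OC(=O)C(C)Br)C(=O)[C@@H](O[Si](C)(C)C(C)(C)C)[C@H]1[C@@H](C)[C@@H](O[Si](C)(C)C(C)(C)C)C=C[C@]1(C)C(=O)CS(=O)(=O)c1ccccc1 | intermediate
27 | γ-lactone (O7–C19(=O)–C17H(CH3)–C8(OH)–C7), ring B open, C4-OTBS | CC(C)(C)[Si](C)(C)OC/C(C)=C(/Cl)[C@@H]2OC(=O)[C@H](C)[C@@]2(O)[C@@H](O[Si](C)(C)C(C)(C)C)[C@H]1[C@@H](C)[C@@H](O[Si](C)(C)C(C)(C)C)C=C[C@]1(C)C(=O)CS(=O)(=O)c1ccccc1 | intermediate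
28 | C4 primary allylic alcohol | OC/C(C)=C(/Cl)[C@@H]2OC(=O)[C@H](C)[C@@]2(O)[C@@H](O[Si](C)(C)C(C)(C)C)[C@H]1[C@@H](C)[C@@H](O[Si](C)(C)C(C)(C)C)C=C[C@]1(C)C(=O)CS(=O)(=O)c1ccccc1 | intermediate
29 | C4 allylic bromide | BrC/C(C)=C(/Cl)[C@@H]2OC(=O)[C@H](C)[C@@]2(O)[C@@H](O[Si](C)(C)C(C)(C)C)[C@H]1[C@@H](C)[C@@H](O[Si](C)(C)C(C)(C)C)C=C[C@]1(C)C(=O)CS(=O)(=O)c1ccccc1 | intermediate
30 | briarane skeleton with ring B closed: 2-ketone, 3-phenylsulfonyl, 9-OTBS, 12β-OTBS, 8-OH | O=C1C(S(=O)(=O)c2ccccc2)C/C(C)=C(/Cl)[C@@H]2OC(=O)[C@H](C)[C@@]2(O)[C@@H](O[Si](C)(C)C(C)(C)C)[C@H]2[C@@H](C)[C@@H](O[Si](C)(C)C(C)(C)C)C=C[C@@]21C | intermediate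
31 | 2-ketone, 9-OTBS, 12β-OTBS | O=C1CC/C(C)=C(/Cl)[C@@H]2OC(=O)[C@H](C)[C@@]2(O)[C@@H](O[Si](C)(C)C(C)(C)C)[C@H]2[C@@H](C)[C@@H](O[Si](C)(C)C(C)(C)C)C=C[C@@]21C | intermediate
32 | (2S)-2-alcohol, 9-OTBS, 12β-OTBS | O[C@H]1CC/C(C)=C(/Cl)[C@@H]2OC(=O)[C@H](C)[C@@]2(O)[C@@H](O[Si](C)(C)C(C)(C)C)[C@H]2[C@@H](C)[C@@H](O[Si](C)(C)C(C)(C)C)C=C[C@@]21C | intermediate
33 | 2-acetate, 9-OTBS, 12β-OTBS | CC(=O)O[C@H]1CC/C(C)=C(/Cl)[C@@H]2OC(=O)[C@H](C)[C@@]2(O)[C@@H](O[Si](C)(C)C(C)(C)C)[C@H]2[C@@H](C)[C@@H](O[Si](C)(C)C(C)(C)C)C=C[C@@]21C | intermediate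
34 | 2-acetate 8,9,12β-triol (12-epimer of the deacetyl target) | CC(=O)O[C@H]1CC/C(C)=C(/Cl)[C@@H]2OC(=O)[C@H](C)[C@@]2(O)[C@@H](O)[C@H]2[C@@H](C)[C@@H](O)C=C[C@@]21C | intermediate
35 | CNP0296164.1 | CC(=O)O[C@H]1CC/C(C)=C(/Cl)[C@@H]2OC(=O)[C@H](C)[C@@]2(O)[C@@H](O)[C@H]2[C@@H](C)[C@H](OC(C)=O)C=C[C@@]21C | target

Total steps: 28. Longest linear sequence: 26 steps (steps 3 to 28, from L-threitol); the fragment of steps 1 and 2 enters at step 16.

**Steps most likely to fail**

Step 9. The tethered cycloaddition may be too slow at temperatures the silyl dienol ether survives, or it may close through the folded transition state and lose the trans ring-fusion selectivity, which would invert C1. The fallback sets out from 12 and comes back at 13. It is a bimolecular, exo-selective Diels–Alder reaction in which the O9 methacrylate is only a spectator ester. Triene 12 would be treated with methacrolein (C=C(C)C=O) bound to aluminium tris(2,6-diphenylphenoxide) in toluene at −78 °C, the bulky Lewis acid enforcing the exo mode and the dienophile entering anti to the C8 branch, to give the exo aldehyde adduct F1. i-Bu2AlH would then reduce the aldehyde and cleave the methacrylate to give the 2,9-diol F2, and Ag2CO3 on Celite (Fétizon oxidation) would close the 1,4-diol to the lactone 13.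

Step 10. Protonation may take the stereoelectronically favoured axial path on the β face, or the strained 11β-methyl ketone may epimerise on work-up; either way facial selectivity at C11 is lost. The fallback sets out from 13 and comes back at 14. It replaces ionic protonation by hydrogen-atom transfer: N-bromosuccinimide in THF at −78 °C would convert the enol ether into the 11-bromo ketone F3 (configuration at C11 immaterial). Bu3SnH with Et3B/air in toluene at −78 °C would then generate the planar C11 radical, which should take hydrogen from the bulky stannane on the open α face to give 14 under neutral conditions.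

Step 23. Intermolecular alkylation (oligomerisation) or O-alkylation may outcompete closure of the ten-membered ring. The fallback sets out from 28 and comes back at 30. It is a Tsuji–Trost macrocyclization: methyl chloroformate and pyridine would convert 28 into the allylic methyl carbonate F4. Pd2(dba)3 (zerovalent palladium) with Ph2PCH2CH2PPh2 in THF at 60 °C under slow addition would ionise it to a π-allyl palladium complex, which the keto sulfone, deprotonated by the released methoxide, should attack at the primary terminus C4 to give 30 without added base.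

Further compounds
F1 | step 9 | exo aldehyde adduct: ring A with C11=C12 TBS enol ether, C1 bearing C15 and CHO (C2), C9 still carrying the methacrylate | CC(C)(C)[Si](C)(C)OC[C@H](OCc1ccc(OC)cc1)[C@@H](OC(=O)C(C)=C)[C@H]1C(C)=C(O[Si](C)(C)C(C)(C)C)CC[C@]1(C)C=O
F2 | step 9 | 2,9-diol: C2 as CH2OH on C1, free C9 hydroxyl, C11=C12 TBS enol ether | CC(C)(C)[Si](C)(C)OC[C@H](OCc1ccc(OC)cc1)[C@@H](O)[C@H]1C(C)=C(O[Si](C)(C)C(C)(C)C)CC[C@]1(C)CO
F3 | step 10 | 11-bromo 12-ketone of the tricyclic lactone (C11 epimers) | CC(C)(C)[Si](C)(C)OC[C@H](OCc1ccc(OC)cc1)[C@H]1OC(=O)[C@@]2(C)CCC(=O)C(C)(Br)[C@H]12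
F4 | step 23 | C4 allylic methyl carbonate of 28 | COC(=O)OC/C(C)=C(/Cl)[C@@H]2OC(=O)[C@H](C)[C@@]2(O)[C@@H](O[Si](C)(C)C(C)(C)C)[C@H]1[C@@H](C)[C@@H](O[Si](C)(C)C(C)(C)C)C=C[C@]1(C)C(=O)CS(=O)(=O)c1ccccc1
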